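In a one-step world, where each starting material takes one coupling partner and nothing else touches either, starting material being the limiting reagent, one quantity stays frozen through a flask: the excess, meaning coupling partner less starting material, 100 mM in the east run and 100 mM in the south-east run.

| flask | starting material | coupling partner | time |
|---|---|---|---|
| east | 50.0 mM | 150 mM |  |
| south-east | 25.0 mM | 125 mM |  |
| south-west | 50.0 mM | 300 mM |  |
| north-east | 75.0 mM | 150 mM |  |
| north | 120 mM | 380 mM | 92 min |

- east run (time / min: [target] / mM): 5.2: 23.7; 16: 38.0; 30: 42.4; 48: 44.1; 69: 44.8; 92: 46.2
- south-east run (time / min: [target] / mM): 5.2: 10.6; 16: 18.3; 30: 21.4; 48: 21.5; 69: 21.9; 92: 23.5
- south-west run (time / min: [target] / mM): 5.2: 33.2; 16: 44.8; 30: 46.9; 48: 48.4; 69: 48.8; 92: 50.2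
- north-east run (time / min: [target] / mM): 5.2: 33.9; 16: 52.8; 30: 60.3; 48: 62.9; 69: 63.6; 92: 64.9

(each reading ± 0.5 mM)

- order of the initial rate in [starting material], near the charge of the east run, the rate being that where two percent of its starting material are target (one fixed amount of target, the same in the runs compared)
- order of the initial rate in [coupling partner], near the charge of the east run, the rate being that where two percent of its starting material are target
- the south-east run starts with 25.0 mM less of starting material and of coupling partner than the east run, and with no target. Compared where both hold the same amount of starting material, once fifteen percent of what the south-east run was charged with has turned into target, is the south-east run faster, slower or alike (within a tenth)?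
- target in the north run at 92 min, as a share of the starting material charged

- Overall: starting material + coupling partner -> target.
- Constant volume, constant temperature.
- Bound and free are read together.
- "The second partner" is coupling partner.
- An order is taken over about fifteen percent of the charge, up and down.

I held two extreme versions of the east run against each other. In the first its excess stays frozen, so that after losing 25.0 mM of starting material it is the south-east run over again, and the ratio of their rates at equal starting material, south-east over east, is one. In the second its excess of 100 mM has vanished by that point, so it holds 25.0 mM of partner beside the 125 mM of the south-east run, and with the rate taken as proportional to partner the ratio is 5.00; I expected the real east run to lie between these two versions.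

To place it I treated partner as frozen over a short stretch (the pseudo-first-order view) and took the logarithmic fall of starting material per minute. The south-east run, from charge to first reading, gave 0.106 /min, and the east run, from first to second reading, across nearly the same amounts, gave 0.0727 /min. The south-east run was therefore faster, with a read ratio of 1.46.

The excess also ranks the last readings as shares of charge: 86.5 % in the north-east run at 75.0 mM, 92.4 % in the east run at 100 mM, and 100 % in the south-west run at 250 mM. The north run, at 260 mM, stands beside the south-west run, so I reckoned it near that last share, higher than the forecast.

The forecast gave orders of 0.97 (0.8 to 1.1) in starting material and 0.8 (0.6 to 1) in coupling partner, called the south-east run faster, and put the north run at 96.5 % (92 % to 99.5 %), on this ground: “East, at equal concentrations, is therefore slower, because it is older and holds more target.”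

The flask gave orders of 1.0 and 0.72, the south-east run faster, and the north run 98.2 %.

    starting material + coupling partner → target (2.610 /M/min)
    starting material + 2 coupling partner → target + coupling partner (12.60 /M²/min)
    2 coupling partner → lost reagent (2.958 /M/min)
    2 coupling partner ⇌ idle reagent dimer, settled at all times (22.20 /M)

The ratio of the south-east run over the east run stands at 1.5 and falls to 1.0 when the reaction of two coupling partner to lost reagent is taken away, because that step removes partner without removing starting material, so the east run no longer holds its excess of 100 mM when it reaches the south-east charge. The north run, charged with an excess of 260 mM, reached 98.2 % of its starting material at 92 min, 2.2 percentage points under the last reading of the south-west run.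

Readings and results are simulated from invented constants.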